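## The problem

Compound 33 is a cis,cis-germacranolide. In germacrane numbering (ring C1 to C10, lactone carbons C11 to C13 on C7, C14 on C10, C15 on C4), a ten-membered carbocycle holds two trisubstituted, ring-cis alkenes (C1=C10 and C4=C5) and is trans-fused at C6–C7 to an α-methylene-γ-butyrolactone. There are four stereocentres (2S, 6R, 7R, 8R). C6, C7 and C8 are contiguous, so C6/C7 can be set together in an open chain and C7 can then steer C8. C2 is separated from them by both alkenes and must be set by a reagent. Four oxygens have to be told apart: the lactone oxygen on C6, the angelate on C8, the primary allylic acetate on C14 and the free allylic hydroxyl on C2. The methylene lactone (a Michael acceptor), the angelate (Z to E isomerisation with base or nucleophiles), the acetate, and a free 8-oxygen that could relactonise onto C12 all exclude strong base and strong nucleophiles late in the route. The feature that opens a short way in is the 1,5-relation of the C2 and C8 oxygens through C1=C10 (C2–C1=C10–C9–C8, with C14 on C10). This pattern is what remains when the C2–C9 bond of a cyclic 1,3-diketone (C2, C9, C8) is replaced by a two-carbon alkyne unit (C1, C10), so the ten-membered ring can be grown from an eight-membered ring in which C4=C5 is necessarily cis.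

## Retrosynthesis

**Unmasking last (33 ⇒ 32 ⇒ 31 ⇒ 30).** The O2–Si bond, the C12 carbonyl level and the C11=C13 bond are removed in that order. The methylene lactone is the most fragile group, so it is made last but one, from lactol 30 by a Mannich condensation at C11 and oxidation of lactol 31. The usual alternative, alkylating a lactone enolate, would not tolerate the two esters; doing it before acylation would cost two protecting-group steps and expose a free 8-oxygen to the lactone. Lactol 30 lacks one carbon and the Michael acceptor. The forward steps require that the lactol reacts through its open hydroxy aldehyde form and that the silyl ether is removed without acyl migration.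

**Esters before the lactone (30 ⇒ 29 ⇒ 26 ⇒ 25).** The lactol is traced to the methyl acetal 29, and the acyl C–O bonds at O8 (from angelic acid 27) and O14 are cut to reach diol 25. While C12 is an acetal tied to O6, the 8-hydroxyl has no lactone to attack and O6 is never free. The primary allylic and the hindered secondary hydroxyl of 25 differ enough to be acylated in turn, with O2 held as a silyl ether. The forward steps require primary-over-secondary acetylation and an angeloylation that keeps the Z-alkene.

**Stereocentres back to carbonyls (25 ⇒ 24 ⇒ 23 ⇒ 22).** Cutting the C8–H, C14–H and C2–H bonds returns C8 and C2 to ketones and C14 to a methyl ester, which is exactly the pattern the key step delivers. C2 is reduced first, by a chiral catalyst. C8 follows under 1,2-induction from C7 in the same operation that reduces the ester. Diketo ester 22 retains only the C6 and C7 stereocentres. The forward steps require discrimination between the conjugated C2 carbonyl and the hindered C8 carbonyl, and Felkin–Anh attack at C8.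

**Two-carbon ring expansion (22 ⇒ 18 + 19).** The C1–C2 and C9–C10 bonds are cut and C2–C9 is restored, giving the silyl enol ether 18 of an eight-membered 1,3-diketone and methyl propiolate 19. End-to-end closures of the ten-membered ring (at C1=C10, C5–C6 or C4=C5) must overcome transannular strain and leave an alkene geometry open. Here the large ring appears by cutting a bond inside a bicycle, C1=C10 inherits the geometry of a cyclobutene, C4=C5 is already fixed, and both new ketones sit where 33 carries oxygen. Enol ether 18 is much simpler: one small ring, two stereocentres. The forward step requires head-to-head photoaddition at C2=C9 and a clean retro-aldol cleavage.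

**Regiodefined enol ether (18 ⇒ 17 ⇒ 16).** The O2–Si bond and the C2 oxidation level are removed. Silylating the cyclic diketone 17 is preferred to silylating an open-chain diketone because in the ring the silyl group cannot migrate between the two oxygens. The forward step requires O-silylation on the less hindered C2 oxygen.

**Eight-membered ring (16 ⇒ 15).** The C4=C5 bond is cut by a ring-closing metathesis transform, which can only give the cis alkene in a ring of this size. The closure is done at the β-hydroxy ketone stage because a chelated open-chain diketone enol would hold the chain ends apart. Diene 15 is acyclic except for the tetrahydrofuran that templates the closure.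

**Chain assembly (15 ⇒ 11 + 13; 13 ⇒ 12; 11 ⇒ 10 ⇒ 9).** The C9–C2 bond is cut by an aldol transform between methyl ketone 11 and 3-methylbut-3-enal 13, which is made from alcohol 12. Acylating 11 with a 3-methylbut-3-enoyl donor was rejected because that donor is deprotonated and isomerised by enolates. Ketone 11 comes from Weinreb amide 10, and 10 from hydroxy acetal 9 by closing O6 onto C12. This one ring protects O6, masks C12 and later templates the metathesis.

**Origin of C6 and C7 (9 ⇒ 8 ⇒ 5 + 6; 5 ⇒ 2 + 3; 2 ⇒ 1).** The C6–C7 bond is cut by an Evans syn-aldol transform between imide 5 and acrolein 6. The 6,7-syn relation of 8 is the one that becomes the trans lactone fusion. Imide 5 comes from acid 2 and auxiliary 3, and 2 from ester 1.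

## Roads not taken

**Alternative 1: Nozaki–Hiyama–Kishi closure at C5–C6.** The cut is the C5–C6 bond of A1, leading to the open-chain (Z)-iodoalkene aldehyde A2. In the forward step CrCl2 (divalent chromium) with catalytic NiCl2 (divalent nickel) would turn the vinyl iodide into a vinylchromium species that adds to the C6 aldehyde, closing the ring and creating the C6 carbinol.
- Merits: the reaction type is known for medium rings, it tolerates the angelate and acetate already present in A2, it keeps the iodoalkene geometry, and after closure only C12 oxidation and lactonisation remain.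
- Weak points: the C6 configuration is created in the macrocyclisation and controlled only by ring conformation. A2 needs both trisubstituted alkenes made with defined geometry in an open chain, and C2, C7 and C8 set acyclically. Its aldehyde is α-branched with a β-acyloxy group, so it can epimerise or eliminate.
- Comparison: as a ring-forming event this is better precedented than step 12, and it carries the full acyl pattern through. The chosen plan sets against it that both ring-cis alkenes come from small rings by construction and that C6/C7 come from an auxiliary aldol, at the price of a photochemical step without direct precedent.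

**Alternative 2: Anionic oxy-Cope ring expansion.** The cut is C8–C9 with C1–C6 rejoined, leading from ketone A3 to the cis-dialkenylcyclohexenol A4. In the forward step KH would form the C6 potassium alkoxide of A4, whose [3,3] shift makes C8–C9, breaks C1–C6 and gives A3 with C1=C10 and the C8 stereocentre (as silicon).
- Merits: a strongly accelerated, known rearrangement with precedent in germacrane work, chirality transfer to C8, and C4=C5 cis from the six-membered ring.
- Weak points: a cis-dialkenyl substrate can react through two chair-like transition states, and only the one with the C1–C2 ring bond axial gives ring-cis C1=C10. A3 lacks C11 to C13 and the C6 and C7 stereocentres, so C7 alkylation and C6 reduction must be controlled on the flexible ring. The later silicon-to-oxygen exchange needs an electrophilic step that competes with two trisubstituted alkenes. KH forces all acylations to the end.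
- Comparison: ring formation is more secure than in the chosen plan. The chosen plan sets against it that only two centres (C2, C8) have to be made on the large ring, both by ketone reduction, and that the sequence after ring formation is shorter.

**Alternative 3: Horner–Wadsworth–Emmons macrocyclisation at C1=C10.** The cut is the C1=C10 bond of A5, leading to the phosphonoacetate aldehyde A6. In the forward step LiCl and a tertiary amine would form the phosphonate anion, which condenses with the C1 aldehyde.
- Merits: mild and well known for macrocyclic enoates. All four stereocentres are in place before ring closure, a real advantage over the chosen plan, which must set C2 and C8 on the ring. A5 corresponds to intermediate 24, so the endgame would be equally short.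
- Weak points: ten is the worst ring size for end-to-end closure, so dimers are likely. The enoate geometry inside a strained ring is not assured. The α-silyloxy aldehyde of A6 can epimerise at C2 under the amine. A6 needs the Z-trisubstituted C4=C5 alkene and four stereocentres assembled on an open chain.
- Comparison: this road is better in precedent and in stereochemical bookkeeping. The chosen plan sets against it that no ten-membered ring is closed end to end, that both alkene geometries are fixed by construction, and that assembly is shorter.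

Key step: step 12

Assumption (remark on the chemistry): the acetal carbon C12 (compounds 10, 11, 14–18, 20–26, 29–31), the carbinol carbon C2 of 15 and 16, and C2/C9 of 20 and 21 are carried as mixtures of epimers, because all of them later become planar or are cleaved; their SMILES leave these centres open. Germacrane numbering is used for locants in the text.

## Route

Step 1
Reactants: 1 methyl 4,4-dimethoxybutanoate
Product: 2 4,4-dimethoxybutanoic acid
Conditions: LiOH·H2O, THF/H2O, rt; 1 M HCl to pH 4, 0 °C; used at once
Reagents that add atoms: lithium hydroxide, [Li+].[OH-]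
Why: Ester saponification; the dimethyl acetal is inert to hydroxide, and the acid is freed only at pH 4 in the cold so that it does not close to the pseudo-ester.

Step 2
Reactants: 2 4,4-dimethoxybutanoic acid; 3 (S)-4-benzyloxazolidin-2-one
Product: 5 (S)-4-benzyl-3-(4,4-dimethoxybutanoyl)oxazolidin-2-one, via mixed pivalic anhydride 4 (not isolated)
Conditions: t-BuCOCl, Et3N, THF, −20 °C; then LiCl, 3, −20 °C → rt
Reagents that add atoms: none
Why: One-pot mixed-anhydride N-acylation of the Evans auxiliary; no acid strong enough to touch the acetal is present.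

Step 3
Reactants: 5 (S)-4-benzyl-3-(4,4-dimethoxybutanoyl)oxazolidin-2-one; 6 acrolein
Product: 8 (S)-4-benzyl-3-[(2S,3R)-2-(2,2-dimethoxyethyl)-3-hydroxypent-4-enoyl]oxazolidin-2-one, via (Z)-dibutylboron enolate 7 (not isolated)
Conditions: n-Bu2BOTf, Et3N, CH2Cl2, −78 → 0 °C; 6, −78 → 0 °C; pH 7 buffer, MeOH, 30% H2O2, 0 °C
Reagents that add atoms: none
Why: Evans syn aldol; the (Z)-boron enolate reacts through a closed Zimmerman–Traxler chair on the face away from the benzyl group, setting C7 and C6 (6R, 6,7-syn), the relation that becomes the trans lactone fusion.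

Step 4
Reactants: 8 aldol adduct
Product: 9 (2S,3R)-2-(2,2-dimethoxyethyl)-3-hydroxy-N-methoxy-N-methylpent-4-enamide
Conditions: MeONHMe·HCl, AlMe3, CH2Cl2, −20 → 0 °C
Reagents that add atoms: N,O-dimethylhydroxylamine hydrochloride, CNOC.Cl
Why: Weinreb transamination of a β-hydroxy imide, assisted by the free hydroxyl as its aluminium alkoxide; it releases the auxiliary and prepares C8 for a single carbanion addition.

Step 5
Reactants: 9 hydroxy Weinreb amide
Product: 10 (2R,3S)-2-ethenyl-N,5-dimethoxy-N-methyloxolane-3-carboxamide (C6–O–C12 cyclic methyl acetal)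
Conditions: pyridinium p-toluenesulfonate (5 mol %), 4 Å molecular sieves, CH2Cl2, rt
Reagents that add atoms: none
Why: Acid-catalysed transacetalisation; O6 closes 5-exo onto the oxocarbenium ion at C12 to give the trans-2,3-disubstituted 2-methoxytetrahydrofuran, which protects O6, masks C12 and later templates the ring closure.

Step 6
Reactants: 10 cyclic acetal Weinreb amide
Product: 11 1-[(2R,3S)-2-ethenyl-5-methoxyoxolan-3-yl]ethan-1-one
Conditions: MeMgBr, THF, 0 °C
Reagents that add atoms: methylmagnesium bromide, C[Mg]Br
Why: Weinreb ketone synthesis; the magnesium chelate stops at the ketone, and the trans-disubstituted ring is the stable arrangement at C7.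

Step 7
Reactants: 12 3-methylbut-3-en-1-ol
Product: 13 3-methylbut-3-enal
Conditions: Dess–Martin periodinane, pyridine, CH2Cl2, 0 °C → rt; used as a cold solution
Reagents that add atoms: none
Why: Buffered Dess–Martin oxidation gives the β,γ-unsaturated aldehyde without the acid or base that would move the double bond into conjugation.

Step 8
Reactants: 11 methyl ketone; 13 3-methylbut-3-enal
Product: 15 1-[(2R,3S)-2-ethenyl-5-methoxyoxolan-3-yl]-3-hydroxy-5-methylhex-5-en-1-one, via lithium enolate 14 (not isolated)
Conditions: LiN(i-Pr)2, THF, −78 °C; then 13, −78 °C; AcOH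
Reagents that add atoms: none
Why: Kinetic deprotonation at the C9 methyl group (not the ring C7–H) and aldol addition form C9–C2; the new carbinol centre is oxidised later, so its configuration does not matter.

Step 9
Reactants: 15 diene hydroxy ketone
Product: 16 (3aS,9aR,8Z)-6-hydroxy-2-methoxy-8-methyl-3,3a,5,6,7,9a-hexahydro-2H-cycloocta[b]furan-4-one
Conditions: second-generation Grubbs catalyst (H2IMes)(PCy3)Cl2Ru=CHPh (10 mol %), CH2Cl2 (2 mM), 40 °C
Reagents that add atoms: none
Why: Ring-closing metathesis of the C5 vinyl group with the 1,1-disubstituted C4 alkene; the trans-fused tetrahydrofuran holds the two chains gauche, the arrangement that allows trisubstituted cyclooctenes to close in trans-bicyclo[6.3.0] systems, and the eight-membered ring can only hold C4=C5 cis.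

Step 10
Reactants: 16 cyclooctenol-one
Product: 17 (3aS,9aR,8Z)-2-methoxy-8-methyl-3,3a,7,9a-tetrahydro-2H-cycloocta[b]furan-4,6(5H)-dione
Conditions: Dess–Martin periodinane, pyridine, CH2Cl2, 0 °C → rt
Reagents that add atoms: none
Why: Dess–Martin oxidation of a β-hydroxy ketone to the 1,3-diketone under non-basic conditions that leave the skipped C4=C5 alkene in place.

Step 11
Reactants: 17 cyclic 1,3-diketone
Product: 18 (3aS,9aR,5E,8Z)-2-methoxy-8-methyl-6-(triethylsilyloxy)-3,3a,7,9a-tetrahydro-2H-cycloocta[b]furan-4-one (C2 silyl enol ether, C8 ketone)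
Conditions: Et3SiCl, Et3N, 4-(dimethylamino)pyridine (5 mol %), CH2Cl2, 0 °C; filtered through Et3N-treated silica and used at once
Reagents that add atoms: chlorotriethylsilane, CC[Si](Cl)(CC)CC
Why: O-silylation of the diketone enolate at O2, which is flanked by CH2, in preference to O8 next to the ring-fusion carbon; in the ring the silyloxy group lies trans to C8 across C2=C9, so no 1,5-silyl shift can scramble the regiochemistry.

Step 12
Reactants: 18 C2 silyl enol ether; 19 methyl propiolate
Product: 22 methyl (3aS,11aR,6E,10Z)-2-methoxy-10-methyl-4,8-dioxo-2,3,3a,4,5,8,9,11a-octahydrocyclodeca[b]furan-6-carboxylate (ten-membered 2,8-diketone with C14 as ester), via cyclobutene silyl ether 20 (not isolated), via cyclobutenol 21 (not isolated)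
Conditions: hν (350–366 nm, Pyrex), 19 (20 equiv), degassed MeCN, −20 °C; evaporate cold; Bu4NF, AcOH (1:1), THF, −20 → 0 °C
Reagents that add atoms: none
Why: Proposed new method: the excited β-silyloxy enone of 18 should add the alkyne stepwise through a triplet 1,4-biradical to give cyclobutene 20, and fluoride then frees the C2 oxygen of this strained β-oxy ketone, which cleaves C2–C9 by retro-aldol reaction to the C8 enolate and, after protonation at C9, to 22. The closest known reactions are the de Mayo reaction (enol derivative plus alkene, then retro-aldol) and the enone–alkyne photocycloaddition to cyclobutenes; their combination on a medium-ring silyl enol ether of a 1,3-diketone has not been shown. The four-membered ring closes by radical recombination across C2=C9, whereas the ten-membered ring is not closed end to end: it appears when the bond shared by the four- and eight-membered rings is cut, so no transannular strain has to be overcome in a cyclisation. C2 and C9 become stereocentres in 20 (cis on the cyclobutene by necessity) but both are planar again in 22, so facial selectivity is irrelevant and C6 and C7 are untouched. The step needs the head-to-head orientation (the ester-bearing C10 to C9, C1 to C2): the acceptor-bearing alkyne carbon is expected to bond to the enone α-carbon, as electron-poor partners do with cyclic enones, and the silyloxy donor at C2 polarises the enone in the same sense. Site selectivity is secured by the preformed C2 enol ether (the C8 enol and C4=C5 are not part of the chromophore), and the fragmentation can only run toward the C8-stabilised carbanion at C9, since neither C1 nor C3 offers comparable stabilisation. The cyclobutene double bond becomes C1=C10 with C2 and C9 cis, the ring-cis geometry of 33. The trans-fused tetrahydrofuran and five sp2 ring atoms should limit the twisting that wastes excited medium-ring enones, long-wavelength light spares the β,γ-unsaturated ketone 20 from 1,3-acyl shift, and acetic acid protonates the enolate before the alkene can move out of conjugation with C2.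

Step 13
Reactants: 22 ten-membered diketo ester
Product: 23 methyl (3aS,8S,11aR,6E,10Z)-8-hydroxy-2-methoxy-10-methyl-4-oxo-2,3,3a,4,5,8,9,11a-octahydrocyclodeca[b]furan-6-carboxylate (2S alcohol, C8 ketone)
Conditions: (R)-1-methyl-3,3-diphenyltetrahydro-1H,3H-pyrrolo[1,2-c][1,3,2]oxazaborole ((R)-Me-CBS, 0.5 equiv), catecholborane, toluene, −78 °C
Reagents that add atoms: none
Why: Corey–Bakshi–Shibata reduction; the catalyst should bind the unhindered, conjugated C2 carbonyl, and with the alkenyl side as the large group the (R)-catalyst delivers hydride to give 2S. Catecholborane at −78 °C reduces 1,2 and should not touch the α-branched C8 ketone unaided.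

Step 14
Reactants: 23 C2 alcohol
Product: 24 methyl (3aS,8S,11aR,6E,10Z)-8-[(tert-butyldimethylsilyl)oxy]-2-methoxy-10-methyl-4-oxo-2,3,3a,4,5,8,9,11a-octahydrocyclodeca[b]furan-6-carboxylate
Conditions: t-BuMe2SiCl, imidazole, DMF, rt
Reagents that add atoms: tert-butylchlorodimethylsilane, CC(C)(C)[Si](C)(C)Cl
Why: Silylation of a secondary allylic alcohol; if 23 rests partly as the transannular C8 hemiketal, only the open secondary hydroxyl is silylated and the equilibrium drains to 24.

Step 15
Reactants: 24 silyl ether keto ester
Product: 25 (3aR,4R,8S,11aR,6E,10Z)-8-[(tert-butyldimethylsilyl)oxy]-6-(hydroxymethyl)-2-methoxy-10-methyl-2,3,3a,4,5,8,9,11a-octahydrocyclodeca[b]furan-4-ol (8R,14-diol)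
Conditions: i-Bu2AlH (5 equiv), CH2Cl2, −78 °C; aq. KNaC4H4O6
Reagents that add atoms: none
Why: i-Bu2AlH reduces the enoate 1,2 to the allylic alcohol and the C8 ketone in one operation; hydride is expected anti to the C7–C6 bond (Felkin–Anh, C6 as the large group, passing the C7–H), which is the face that gives 8R.

Step 16
Reactants: 25 diol
Product: 26 [(3aR,4R,8S,11aR,6E,10Z)-8-[(tert-butyldimethylsilyl)oxy]-4-hydroxy-2-methoxy-10-methyl-2,3,3a,4,5,8,9,11a-octahydrocyclodeca[b]furan-6-yl]methyl acetate
Conditions: Ac2O (1.1 equiv), 2,4,6-collidine, CH2Cl2, −20 → 0 °C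
Reagents that add atoms: acetic anhydride, CC(=O)OC(C)=O
Why: Selective acylation of the primary allylic hydroxyl over the hindered secondary 8-hydroxyl with a weak base and a limited amount of anhydride.

Step 17
Reactants: 26 hydroxy acetate; 27 angelic acid
Product: 29 (3aR,4R,8S,11aR,6E,10Z)-6-(acetoxymethyl)-8-[(tert-butyldimethylsilyl)oxy]-2-methoxy-10-methyl-2,3,3a,4,5,8,9,11a-octahydrocyclodeca[b]furan-4-yl (Z)-2-methylbut-2-enoate, via mixed trichlorobenzoic anhydride 28 (not isolated)
Conditions: 27, 2,4,6-trichlorobenzoyl chloride, Et3N, toluene, rt; then 26, 80 °C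
Reagents that add atoms: none
Why: Yamaguchi-type esterification through the preformed mixed anhydride without a nucleophilic catalyst, the variant that gives angelates without Z to E isomerisation; O2 is silylated and O6 is locked in the acetal, so only O8 can react.

Step 18
Reactants: 29 angelate acetal
Product: 30 the corresponding lactol (2-hydroxy in place of 2-methoxy; germacrane 6,12-lactol)
Conditions: AcOH/THF/H2O (3:1:1), 35 °C
Reagents that add atoms: water, O
Why: Mild hydrolysis of the 2-methoxytetrahydrofuran, which is much faster than loss of the secondary silyl ether; with O8 and O14 acylated only O6 can hold the C12 aldehyde, so a single lactol forms.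

Step 19
Reactants: 30 lactol
Product: 31 the 3-methylidene lactol (C11=C13 in place, C12 still a lactol)
Conditions: 37% aq. CH2O, pyrrolidine (20 mol %), propionic acid (20 mol %), i-PrOH, 45 °C
Reagents that add atoms: formaldehyde, C=O
Why: Amine-catalysed Mannich condensation and elimination (α-methylenation of an enolisable aldehyde); the lactol reacts through its open hydroxy aldehyde via the enamine and recloses, and the near-neutral medium leaves the acetate and the angelate untouched.

Step 20
Reactants: 31 methylidene lactol
Product: 32 (3aR,4R,8S,11aR,6E,10Z)-6-(acetoxymethyl)-8-[(tert-butyldimethylsilyl)oxy]-10-methyl-3-methylidene-2-oxo-2,3,3a,4,5,8,9,11a-octahydrocyclodeca[b]furan-4-yl (Z)-2-methylbut-2-enoate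
Conditions: PhI(OAc)2, (2,2,6,6-tetramethylpiperidin-1-yl)oxyl (TEMPO, 10 mol %), CH2Cl2, rt
Reagents that add atoms: none
Why: Oxoammonium oxidation of a lactol to the lactone under neutral conditions; no other free hydroxyl is present and the alkenes are inert.

Step 21
Reactants: 32 silyl ether
Product: 33 CNP0151426.1, (3aR,4R,8S,11aR,6E,10Z)-6-(acetoxymethyl)-8-hydroxy-10-methyl-3-methylidene-2-oxo-2,3,3a,4,5,8,9,11a-octahydrocyclodeca[b]furan-4-yl (Z)-2-methylbut-2-enoate (germacrane 2S,6R,7R,8R)
Conditions: HF·pyridine, pyridine, THF, 0 °C → rt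
Reagents that add atoms: none
Why: Buffered acidic fluoride removes the secondary silyl ether without the basic conditions that would cause acyl migration, tiglate formation or conjugate addition to the methylene lactone.

## Compound list

1 | methyl 4,4-dimethoxybutanoate | COC(=O)CCC(OC)OC | starting material
2 | 4,4-dimethoxybutanoic acid | OC(=O)CCC(OC)OC | intermediate
3 | (S)-4-benzyloxazolidin-2-one | O=C1N[C@@H](Cc2ccccc2)CO1 | starting material
4 | 4,4-dimethoxybutanoic pivalic anhydride | COC(OC)CCC(=O)OC(=O)C(C)(C)C | intermediate (not isolated)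
5 | (S)-4-benzyl-3-(4,4-dimethoxybutanoyl)oxazolidin-2-one | COC(OC)CCC(=O)N1C(=O)OC[C@@H]1Cc1ccccc1 | intermediate
6 | acrolein | C=CC=O | starting material
7 | (Z)-dibutylboron enolate of 5 | CCCCB(CCCC)O/C(=C\CC(OC)OC)N1C(=O)OC[C@@H]1Cc1ccccc1 | intermediate (not isolated)
8 | (S)-4-benzyl-3-[(2S,3R)-2-(2,2-dimethoxyethyl)-3-hydroxypent-4-enoyl]oxazolidin-2-one | COC(OC)C[C@H](C(=O)N1C(=O)OC[C@@H]1Cc1ccccc1)[C@H](O)C=C | intermediate
9 | (2S,3R)-2-(2,2-dimethoxyethyl)-3-hydroxy-N-methoxy-N-methylpent-4-enamide | COC(OC)C[C@H](C(=O)N(C)OC)[C@H](O)C=C | intermediate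
10 | (2R,3S)-2-ethenyl-N,5-dimethoxy-N-methyloxolane-3-carboxamide | CON(C)C(=O)[C@H]1CC(OC)O[C@@H]1C=C | intermediate
11 | 1-[(2R,3S)-2-ethenyl-5-methoxyoxolan-3-yl]ethan-1-one | CC(=O)[C@H]1CC(OC)O[C@@H]1C=C | intermediate
12 | 3-methylbut-3-en-1-ol | CC(=C)CCO | starting material
13 | 3-methylbut-3-enal | CC(=C)CC=O | intermediate
14 | lithium enolate of 11 | [Li]OC(=C)[C@H]1CC(OC)O[C@@H]1C=C | intermediate (not isolated)
15 | 1-[(2R,3S)-2-ethenyl-5-methoxyoxolan-3-yl]-3-hydroxy-5-methylhex-5-en-1-one | CC(=C)CC(O)CC(=O)[C@H]1CC(OC)O[C@@H]1C=C | intermediate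
16 | (3aS,9aR,8Z)-6-hydroxy-2-methoxy-8-methyl-3,3a,5,6,7,9a-hexahydro-2H-cycloocta[b]furan-4-one | C1C(OC)O[C@@H]2/C=C(/C)CC(O)CC(=O)[C@@H]12 | intermediate
17 | (3aS,9aR,8Z)-2-methoxy-8-methyl-3,3a,7,9a-tetrahydro-2H-cycloocta[b]furan-4,6(5H)-dione | C1C(OC)O[C@@H]2/C=C(/C)CC(=O)CC(=O)[C@@H]12 | intermediate
18 | (3aS,9aR,5E,8Z)-2-methoxy-8-methyl-6-(triethylsilyloxy)-3,3a,7,9a-tetrahydro-2H-cycloocta[b]furan-4-one | C1C(OC)O[C@@H]2/C=C(/C)C/C(O[Si](CC)(CC)CC)=C\C(=O)[C@@H]12 | intermediate (key-step precursor)
19 | methyl propiolate | C#CC(=O)OC | starting material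
20 | tricyclic cyclobutene photoadduct (C1–C2 and C9–C10 bonded, C2 triethylsilyl ether, C10 methyl ester, C8 ketone) | C1C(OC)O[C@@H]2/C=C(/C)CC3(O[Si](CC)(CC)CC)C=C(C(=O)OC)C3C(=O)[C@@H]12 | intermediate (not isolated)
21 | tricyclic cyclobutenol (20 without the silyl group) | C1C(OC)O[C@@H]2/C=C(/C)CC3(O)C=C(C(=O)OC)C3C(=O)[C@@H]12 | intermediate (not isolated)
22 | methyl (3aS,11aR,6E,10Z)-2-methoxy-10-methyl-4,8-dioxo-2,3,3a,4,5,8,9,11a-octahydrocyclodeca[b]furan-6-carboxylate | C1C(OC)O[C@@H]2/C=C(/C)CC(=O)/C=C(/C(=O)OC)CC(=O)[C@@H]12 | intermediate (key-step product)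
23 | methyl (3aS,8S,11aR,6E,10Z)-8-hydroxy-2-methoxy-10-methyl-4-oxo-2,3,3a,4,5,8,9,11a-octahydrocyclodeca[b]furan-6-carboxylate | C1C(OC)O[C@@H]2/C=C(/C)C[C@H](O)/C=C(/C(=O)OC)CC(=O)[C@@H]12 | intermediate
24 | methyl (3aS,8S,11aR,6E,10Z)-8-[(tert-butyldimethylsilyl)oxy]-2-methoxy-10-methyl-4-oxo-2,3,3a,4,5,8,9,11a-octahydrocyclodeca[b]furan-6-carboxylate | C1C(OC)O[C@@H]2/C=C(/C)C[C@H](O[Si](C)(C)C(C)(C)C)/C=C(/C(=O)OC)CC(=O)[C@@H]12 | intermediate
25 | (3aR,4R,8S,11aR,6E,10Z)-8-[(tert-butyldimethylsilyl)oxy]-6-(hydroxymethyl)-2-methoxy-10-methyl-2,3,3a,4,5,8,9,11a-octahydrocyclodeca[b]furan-4-ol | C1C(OC)O[C@@H]2/C=C(/C)C[C@H](O[Si](C)(C)C(C)(C)C)/C=C(/CO)C[C@@H](O)[C@@H]12 | intermediate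
26 | [(3aR,4R,8S,11aR,6E,10Z)-8-[(tert-butyldimethylsilyl)oxy]-4-hydroxy-2-methoxy-10-methyl-2,3,3a,4,5,8,9,11a-octahydrocyclodeca[b]furan-6-yl]methyl acetate | C1C(OC)O[C@@H]2/C=C(/C)C[C@H](O[Si](C)(C)C(C)(C)C)/C=C(/COC(C)=O)C[C@@H](O)[C@@H]12 | intermediate
27 | angelic acid, (Z)-2-methylbut-2-enoic acid | C/C=C(/C)C(=O)O | starting material
28 | angelic 2,4,6-trichlorobenzoic anhydride | C/C=C(/C)C(=O)OC(=O)c1c(Cl)cc(Cl)cc1Cl | intermediate (not isolated)
29 | (3aR,4R,8S,11aR,6E,10Z)-6-(acetoxymethyl)-8-[(tert-butyldimethylsilyl)oxy]-2-methoxy-10-methyl-2,3,3a,4,5,8,9,11a-octahydrocyclodeca[b]furan-4-yl (Z)-2-methylbut-2-enoate | C1C(OC)O[C@@H]2/C=C(/C)C[C@H](O[Si](C)(C)C(C)(C)C)/C=C(/COC(C)=O)C[C@@H](OC(=O)/C(C)=C\C)[C@@H]12 | intermediate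
30 | lactol of 29 (2-hydroxy in place of 2-methoxy) | C1C(O)O[C@@H]2/C=C(/C)C[C@H](O[Si](C)(C)C(C)(C)C)/C=C(/COC(C)=O)C[C@@H](OC(=O)/C(C)=C\C)[C@@H]12 | intermediate
31 | 3-methylidene lactol | C=C1C(O)O[C@@H]2/C=C(/C)C[C@H](O[Si](C)(C)C(C)(C)C)/C=C(/COC(C)=O)C[C@@H](OC(=O)/C(C)=C\C)[C@@H]12 | intermediate
32 | (3aR,4R,8S,11aR,6E,10Z)-6-(acetoxymethyl)-8-[(tert-butyldimethylsilyl)oxy]-10-methyl-3-methylidene-2-oxo-2,3,3a,4,5,8,9,11a-octahydrocyclodeca[b]furan-4-yl (Z)-2-methylbut-2-enoate | C=C1C(=O)O[C@@H]2/C=C(/C)C[C@H](O[Si](C)(C)C(C)(C)C)/C=C(/COC(C)=O)C[C@@H](OC(=O)/C(C)=C\C)[C@@H]12 | intermediate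
33 | CNP0151426.1, (3aR,4R,8S,11aR,6E,10Z)-6-(acetoxymethyl)-8-hydroxy-10-methyl-3-methylidene-2-oxo-2,3,3a,4,5,8,9,11a-octahydrocyclodeca[b]furan-4-yl (Z)-2-methylbut-2-enoate | C=C1C(=O)O[C@@H]2/C=C(/C)C[C@H](O)/C=C(/COC(C)=O)C[C@@H](OC(=O)/C(C)=C\C)[C@@H]12 | target

## Step count and least certain steps

Total: 21 steps. Longest linear sequence: 20 steps (steps 1–6 and 8–21); step 7 is a one-step branch that supplies aldehyde 13.

**Step 12 (key step).** The alkyne may add partly head-to-tail, and the cyclobutenyl ketone 20 may be consumed by secondary photoreaction (1,3-acyl shift) before it is fragmented. Both processes are specific to the alkyne partner. The fallback is a de Mayo reaction with an alkene, which is known chemistry. It sets out from 18: irradiation with commercial methyl (E)-3-methoxyacrylate, whose donor carbon (future C1) and acceptor carbon (future C10) are polarised in the sense that puts C10 on C9, should give the saturated cyclobutane photoadduct F1, which is not a β,γ-unsaturated ketone. Bu4NF/AcOH fragments it to the ten-membered β-methoxy diketo ester F2, and DBU eliminates methanol across C1–C10 through the ester enolate (E1cB). The route is rejoined at 22. In this variant the C1=C10 geometry rests on the thermodynamic preference for the ester trans to the C2 ketone, not on a cyclobutene.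

**Step 11.** Silylation may occur partly on the C8 oxygen, or the silyl group may exchange between the two oxygens during handling. The fallback never makes C2 a carbonyl. It sets out from 16: Et3SiCl/imidazole gives the C2 triethylsilyl ether F3; LiN(i-Pr)2 with Me3SiCl present (in situ quench, −78 °C) deprotonates at C9 and gives the trimethylsilyl enol ether F4; Saegusa–Ito oxidation with Pd(OAc)2 (divalent palladium) in MeCN places the double bond at C2=C9. The route is rejoined at 18.

**Step 13.** The catalyst may discriminate poorly between the C2 and C8 carbonyls, or the conformational bias of the ring may override the catalyst and give poor facial selectivity. The fallback uses substrate control plus inversion. It sets out from 22: Luche reduction (NaBH4, CeCl3·7H2O, MeOH, −78 °C) reduces only the conjugated C2 ketone; if it gives the 2R alcohol F5, Mitsunobu reaction with 4-nitrobenzoic acid (PPh3, DIAD) gives the inverted 2S 4-nitrobenzoate F6, and K2CO3/MeOH removes the ester. The route is rejoined at 23.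

**Step 15.** Hydride delivery at C8 may follow the ring conformation and not the Felkin–Anh preference, giving the 8S alcohol. The fallback installs the ester with inversion. It sets out from 24: the 8S diol F7 is acetylated at O14 as in step 16 to the 8S hydroxy acetate F8, and Mitsunobu esterification with angelic acid 27 (PPh3, DIAD, toluene) inverts C8 as it forms the angelate. The route is rejoined at 29.

**Step 19.** The condensation may be slow because only a small share of 30 is present as the open aldehyde, and the amine may add reversibly to the product. The fallback moves the methylenation ahead of the acylations and uses a lactone enolate. It sets out from 25: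
- NaH and 4-methoxybenzyl chloride give the bis(4-methoxybenzyl) ether F9.
- AcOH/THF/H2O gives the lactol F10, and PhI(OAc)2/TEMPO gives the saturated lactone F11.
- LiN(SiMe3)2 and then CH2=NMe2+ I− give the Mannich base F12; MeI gives the methiodide F13; NaHCO3 gives the methylene lactone F14.
- 2,3-Dichloro-5,6-dicyano-1,4-benzoquinone in wet CH2Cl2 gives the diol F15, and selective acetylation gives the hydroxy acetate F16.
- Angeloylation as in step 17 rejoins the route at 32.

## Further compounds

F1 | step 12 | cyclobutane photoadduct of 18 with methyl (E)-3-methoxyacrylate (C1 methoxy, C10 ester, C2 triethylsilyl ether) | C1C(OC)O[C@@H]2/C=C(/C)CC3(O[Si](CC)(CC)CC)C(OC)C(C(=O)OC)C3C(=O)[C@@H]12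
F2 | step 12 | ten-membered 1-methoxy-2,8-diketone C14 methyl ester | C1C(OC)O[C@@H]2/C=C(/C)CC(=O)C(OC)C(C(=O)OC)CC(=O)[C@@H]12
F3 | step 11 | C2 triethylsilyl ether of 16 | C1C(OC)O[C@@H]2/C=C(/C)CC(O[Si](CC)(CC)CC)CC(=O)[C@@H]12
F4 | step 11 | C8 trimethylsilyl enol ether (C8=C9) of F3 | C1C(OC)O[C@@H]2/C=C(/C)CC(O[Si](CC)(CC)CC)/C=C(/O[Si](C)(C)C)[C@@H]12
F5 | step 13 | 2R epimer of 23 | C1C(OC)O[C@@H]2/C=C(/C)C[C@@H](O)/C=C(/C(=O)OC)CC(=O)[C@@H]12
F6 | step 13 | 2S 4-nitrobenzoate of 23 | C1C(OC)O[C@@H]2/C=C(/C)C[C@H](OC(=O)c3ccc(cc3)[N+](=O)[O-])/C=C(/C(=O)OC)CC(=O)[C@@H]12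
F7 | step 15 | 8S epimer of diol 25 | C1C(OC)O[C@@H]2/C=C(/C)C[C@H](O[Si](C)(C)C(C)(C)C)/C=C(/CO)C[C@H](O)[C@@H]12
F8 | step 15 | 8S epimer of hydroxy acetate 26 | C1C(OC)O[C@@H]2/C=C(/C)C[C@H](O[Si](C)(C)C(C)(C)C)/C=C(/COC(C)=O)C[C@H](O)[C@@H]12
F9 | step 19 | 8,14-bis(4-methoxybenzyl) ether of 25 | C1C(OC)O[C@@H]2/C=C(/C)C[C@H](O[Si](C)(C)C(C)(C)C)/C=C(/COCc3ccc(OC)cc3)C[C@@H](OCc3ccc(OC)cc3)[C@@H]12
F10 | step 19 | lactol of F9 | C1C(O)O[C@@H]2/C=C(/C)C[C@H](O[Si](C)(C)C(C)(C)C)/C=C(/COCc3ccc(OC)cc3)C[C@@H](OCc3ccc(OC)cc3)[C@@H]12
F11 | step 19 | saturated 6,12-lactone bis(4-methoxybenzyl) ether | C1C(=O)O[C@@H]2/C=C(/C)C[C@H](O[Si](C)(C)C(C)(C)C)/C=C(/COCc3ccc(OC)cc3)C[C@@H](OCc3ccc(OC)cc3)[C@@H]12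
F12 | step 19 | C11 (dimethylamino)methyl lactone (Mannich base) | CN(C)CC1C(=O)O[C@@H]2/C=C(/C)C[C@H](O[Si](C)(C)C(C)(C)C)/C=C(/COCc3ccc(OC)cc3)C[C@@H](OCc3ccc(OC)cc3)[C@@H]12
F13 | step 19 | methiodide of F12 | C[N+](C)(C)CC1C(=O)O[C@@H]2/C=C(/C)C[C@H](O[Si](C)(C)C(C)(C)C)/C=C(/COCc3ccc(OC)cc3)C[C@@H](OCc3ccc(OC)cc3)[C@@H]12.[I-]
F14 | step 19 | α-methylene lactone bis(4-methoxybenzyl) ether | C=C1C(=O)O[C@@H]2/C=C(/C)C[C@H](O[Si](C)(C)C(C)(C)C)/C=C(/COCc3ccc(OC)cc3)C[C@@H](OCc3ccc(OC)cc3)[C@@H]12
F15 | step 19 | α-methylene lactone 8,14-diol (O2 silyl ether) | C=C1C(=O)O[C@@H]2/C=C(/C)C[C@H](O[Si](C)(C)C(C)(C)C)/C=C(/CO)C[C@@H](O)[C@@H]12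
F16 | step 19 | α-methylene lactone 8-hydroxy 14-acetate (O2 silyl ether) | C=C1C(=O)O[C@@H]2/C=C(/C)C[C@H](O[Si](C)(C)C(C)(C)C)/C=C(/COC(C)=O)C[C@@H](O)[C@@H]12
A1 | alternative 1 | ten-membered C6 alcohol with C12 silyl ether (product of the chromium-mediated closure) | O[C@@H]1/C=C(/C)C[C@H](O[Si](C)(C)C(C)(C)C)/C=C(/COC(C)=O)C[C@@H](OC(=O)/C(C)=C\C)[C@H]1C(=C)CO[Si](CC)(CC)CC
A2 | alternative 1 | open-chain (Z)-C5 iodoalkene C6 aldehyde | I/C=C(/C)C[C@H](O[Si](C)(C)C(C)(C)C)/C=C(/COC(C)=O)C[C@@H](OC(=O)/C(C)=C\C)[C@H](C=O)C(=C)CO[Si](CC)(CC)CC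
A3 | alternative 2 | ten-membered C6 ketone with C8 dimethylphenylsilyl group (oxy-Cope product) | O=C1/C=C(/C)C[C@H](O[Si](C)(C)C(C)(C)C)/C=C(/CO[Si](C)(C)C(C)(C)C)C[C@@H]([Si](C)(C)c2ccccc2)C1
A4 | alternative 2 | cis-dialkenylcyclohexenol (C6 carbinol with (E)-2-(dimethylphenylsilyl)vinyl, cis to the C1 propen-2-yl group that carries C14) | O[C@]1(/C=C/[Si](C)(C)c2ccccc2)C=C(C)C[C@H](O[Si](C)(C)C(C)(C)C)[C@H]1C(=C)CO[Si](C)(C)C(C)(C)C
A5 | alternative 3 | ten-membered ring with C14 methyl ester (olefination product) | CC[Si](CC)(CC)O[C@@H]1/C=C(/C)C[C@H](O[Si](C)(C)C(C)(C)C)/C=C(/C(=O)OC)C[C@@H](OCc2ccc(OC)cc2)[C@H]1CC(OC)OC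
A6 | alternative 3 | open-chain C1 aldehyde C10 phosphonoacetate | O=C[C@@H](O[Si](C)(C)C(C)(C)C)C/C(C)=C\[C@@H](O[Si](CC)(CC)CC)[C@H](CC(OC)OC)[C@H](OCc1ccc(OC)cc1)CC(C(=O)OC)P(=O)(OC)OC
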